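**Plan**

- Labdane numbering is used throughout, including for the open-chain precursors: C4 carries CH2OAc, C10 the angular CH3, C8 the OH, C9 the side chain.
- Retrosynthetic cuts, in order: first the O18–acetyl bond and the C15 ester, then C13=C14 back to a C13 methyl ketone. C8–OH and C13=O are then folded into a cyclic enol ether and a 3β-OH is added. Finally C8–O, C9–C10 and C4–C5 are cut together, leaving a linear 3,4-epoxy-dienone.
- Enabling feature: rings A and B form a trans-decalin whose C4, C5, C10, C9 and equatorial C8–O bond show the anti-addition pattern of an all-E polyprenyl chain. The C13 carbonyl oxygen reaches C8 through a six-membered ring (O, C8, C9, C11, C12, C13).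
- Forward: farnesylacetone is hydroxylated at C18, epoxidised and silylated. One cationic cascade then closes ring A, ring B and the dihydropyran in that order. C3 is deoxygenated while the pyran still masks C8–OH and C13=O, the pyran is opened, C14–C15 are added, and the end groups are adjusted.
- Stereochemistry: Sharpless epoxidation with L-(+)-tartrate sets C3 and C4. Inversion at C4, the two E alkenes and a chair–chair fold relay this to C4, C5, C10, C9 and C8. C3 is erased later, and 13E comes from the olefination.

Key step: step 4

Assumption: (5E,9E)-farnesylacetone is taken as purchasable in geometrically pure form; material containing Z isomers would first be purified on AgNO3-impregnated silica.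

**Step 1**
Reactants: 1 (5E,9E)-farnesylacetone
Product: 2 (5E,9E,13E)-15-hydroxy-6,10,14-trimethylpentadeca-5,9,13-trien-2-one
Conditions: SeO2 (cat.), t-BuOOH, salicylic acid (cat.), CH2Cl2, 0 °C to rt, stopped at partial conversion
Reagents that add atoms: tert-butyl hydroperoxide, CC(C)(C)OO
Why: The catalytic SeO2 allylic hydroxylation (Riley oxidation; ene reaction then [2,3]-shift) should be fastest at the least hindered terminal isopropylidene group and oxidise only its E-methyl, so CH2OH ends trans to the chain, while the methyl ketone is not attacked at this temperature.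

**Step 2**
Reactants: 2 allylic alcohol; 3 L-(+)-diethyl tartrate (ligand on titanium, substoichiometric, not incorporated)
Product: 4 (13S,14S)-13,14-epoxy-15-hydroxy-6,10,14-trimethylpentadeca-5,9-dien-2-one (CH2OH trans to the chain on the oxirane; labdane C3 = S, C4 = S)
Conditions: Ti(Oi-Pr)4 (cat.), 3 (cat.), t-BuOOH, 4 Å MS, CH2Cl2, −20 °C
Reagents that add atoms: tert-butyl hydroperoxide, CC(C)(C)OO
Why: The Sharpless asymmetric epoxidation reacts only at the hydroxyl-bound alkene, so the two isolated alkenes and the ketone are spared, and with the (R,R)-tartrate an E-allylic alcohol should give the (2S,3S)-type epoxy alcohol, which sets both oxirane carbons.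

**Step 3**
Reactants: 4 epoxy alcohol
Product: 5 (13S,14S)-15-(tert-butyldimethylsilyloxy)-13,14-epoxy-6,10,14-trimethylpentadeca-5,9-dien-2-one (18-silyloxy-3,4-epoxide in labdane numbering)
Conditions: TBSCl, imidazole, CH2Cl2, 0 °C to rt
Reagents that add atoms: tert-butyldimethylsilyl chloride, CC(C)(C)[Si](C)(C)Cl
Why: Imidazole-mediated silylation of a primary alcohol is mild enough for the epoxide and ketone, and a silyl ether is preferred to an ester because it has no carbonyl that could bridge to C4 in step 4.

**Step 4**
Reactants: 5 silyloxy epoxy dienone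
Product: 6 18-(tert-butyldimethylsilyloxy)-8α,13-epoxy-14,15-dinorlabd-12-en-3β-ol (trans-anti-trans tricycle; 5α-H, 9α-H, 10β-CH3, 8β-CH3, 4β-CH3, 4α-CH2OSi)
Conditions: MeAlCl2 (2.2 equiv), CH2Cl2, −78 °C; then Et3N, aq. NaHCO3
Reagents that add atoms: none
Why: MeAlCl2 binds the epoxide oxygen and loosens its bond to the fully substituted C4; the C5=C10 alkene attacks C4 opposite to that oxygen, the C8=C9 alkene attacks the emerging C10 cation, the C13 carbonyl oxygen closes on the C8 cation, and the oxocarbenium ion sheds H-12 (consumed by the Al–CH3 bond) to leave the enol ether. It merges two known reaction types, the Lewis-acid epoxide-initiated polyene cyclisation and the acid cyclisation of polyprenyl methyl ketones to bicyclic enol ethers. Ring A closes 6-endo (both alkene carbons and both epoxide carbons end in the ring, the epoxide opening at its tertiary end), ring B closes 6-endo-trig, and the dihydropyran closes as a six-membered oxygen capture of a tertiary cation in which the C=O bond becomes endocyclic. C3 keeps its C–O bond and configuration (3β, equatorial) and so selects one of the two mirror-image chair–chair folds; C4 is set by inversion, making CH2OSi (trans to the chain on the oxirane) equatorial α and CH3 axial β; anti addition across the E C5=C10 alkene gives 5α-H and 10β-CH3, and anti addition across the E C8=C9 alkene gives 9α-H with C8–O antiperiplanar to C9–C10, hence equatorial α, and 8-CH3 axial β. The step needs opening at C4 rather than C3, full bicyclisation rather than a C3-to-C4 hydride shift or early proton loss, and oxygen capture rather than elimination at C8; the tertiary character of C4, the low temperature with a proton-scavenging Lewis acid and the strain-free six-membered reach of the ketone should secure these. One equivalent of Lewis acid is allowed for the ketone, whose aluminium complex is labile, and the position of the enol-ether double bond does not matter because step 7 converges on one ketone.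

**Step 5**
Reactants: 6 tricyclic alcohol
Product: 7 O-[18-(tert-butyldimethylsilyloxy)-8α,13-epoxy-14,15-dinorlabd-12-en-3β-yl] 1H-imidazole-1-carbothioate
Conditions: Im2C=S, DMAP (cat.), ClCH2CH2Cl, 80 °C
Reagents that add atoms: 1,1'-thiocarbonyldiimidazole, S=C(n1ccnc1)n1ccnc1
Why: Thioacyl transfer to the only free hydroxyl gives the Barton–McCombie precursor under neutral conditions, which avoids the O18-to-O3 silyl shift that a metal alkoxide (xanthate protocol) could trigger and leaves the acid-labile enol ether intact.

**Step 6**
Reactants: 7 thiocarbonylimidazolide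
Product: 8 18-(tert-butyldimethylsilyloxy)-8α,13-epoxy-14,15-dinorlabd-12-ene
Conditions: n-Bu3SnH, AIBN (cat.), toluene, 110 °C
Reagents that add atoms: none
Why: In the Barton–McCombie deoxygenation the stannyl radical adds to C=S and the released secondary C3 radical takes hydrogen from the stannane, so C3 ceases to be a stereocentre, while the silyl ether and the enol ether (still masking the 8-OH and the ketone) are inert to the neutral chain.

**Step 7**
Reactants: 8 enol ether
Product: 9 18-(tert-butyldimethylsilyloxy)-8α-hydroxy-14,15-dinorlabdan-13-one (in equilibrium with its cyclic hemiketal)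
Conditions: 0.1 M aq. HCl–THF, 0 °C to rt; NaHCO3 work-up, used without acidic chromatography
Reagents that add atoms: water, O
Why: Acid-catalysed enol ether hydrolysis (C12 protonation, water addition at C13, hemiketal opening) breaks only the C13–O bond, so the C8–O bond and its configuration are kept, and dilute cold acid should spare the primary silyl ether and the tertiary alcohol.

**Step 8**
Reactants: 9 hydroxy ketone; 10 triethyl phosphonoacetate
Product: 11 ethyl (13E)-18-(tert-butyldimethylsilyloxy)-8α-hydroxylabd-13-en-15-oate
Conditions: 10, NaH, THF, 0 °C; then 9, 0 °C to reflux; chromatographic removal of the minor geometric isomer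
Reagents that add atoms: triethyl phosphonoacetate, CCOC(=O)CP(=O)(OCC)OCC
Why: The Horner–Wadsworth–Emmons olefination drains the open ketone from its hemiketal equilibrium and, through reversible addition, should place the ester trans to the larger C12 chain (13E), an excess of the stabilised anion tolerating the free tertiary hydroxyl.

**Step 9**
Reactants: 11 silyl ether ester
Product: 13 (13E)-8α,18-dihydroxylabd-13-en-15-oic acid, via diol ester 12 (not isolated)
Conditions: TBAF, THF, rt; then LiOH, MeOH–H2O, 50 °C, same flask; cold dilute HCl to pH 3–4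
Reagents that add atoms: lithium hydroxide, [Li+].[OH-]
Why: Fluoride-induced Si–O cleavage followed by acyl-oxygen saponification of the ethyl ester touches no stereocentre and should not move the conjugated E alkene, and brief cold acidification preserves the tertiary alcohol.

**Step 10**
Reactants: 13 dihydroxy acid
Product: 15 (13E)-18-acetoxy-8α-hydroxylabd-13-en-15-oic acid, (4R,5R,8R,9R,10S), the target, via mixed anhydride 14 (not isolated)
Conditions: Ac2O, pyridine, rt; then H2O, rt
Reagents that add atoms: acetic anhydride, CC(=O)OC(C)=O
Why: Pyridine-mediated acetylation should take the primary C18 hydroxyl and leave the hindered tertiary C8 hydroxyl, which needs DMAP or heat, while the carboxyl group passes through mixed anhydride 14, which water cleaves at its more electrophilic acetyl carbonyl during the quench.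

**Compound list**

| No. | Name | SMILES | Role |
|---|---|---|---|
| 1 | (5E,9E)-farnesylacetone | CC(=O)CC/C=C(\C)CC/C=C(\C)CCC=C(C)C | starting material |
| 2 | (5E,9E,13E)-15-hydroxy-6,10,14-trimethylpentadeca-5,9,13-trien-2-one | CC(=O)CC/C=C(\C)CC/C=C(\C)CC/C=C(\C)CO | intermediate |
| 3 | L-(+)-diethyl tartrate, (2R,3R) | CCOC(=O)[C@H](O)[C@@H](O)C(=O)OCC | starting material |
| 4 | (13S,14S)-13,14-epoxy-15-hydroxy-6,10,14-trimethylpentadeca-5,9-dien-2-one | CC(=O)CC/C=C(\C)CC/C=C(\C)CC[C@@H]1O[C@@]1(C)CO | intermediate |
| 5 | (13S,14S)-15-(tert-butyldimethylsilyloxy)-13,14-epoxy-6,10,14-trimethylpentadeca-5,9-dien-2-one | CC(=O)CC/C=C(\C)CC/C=C(\C)CC[C@@H]1O[C@@]1(C)CO[Si](C)(C)C(C)(C)C | intermediate |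
| 6 | 18-(tert-butyldimethylsilyloxy)-8α,13-epoxy-14,15-dinorlabd-12-en-3β-ol | CC(C)(C)[Si](C)(C)OC[C@]1(C)[C@@H](O)CC[C@]2(C)[C@H]3CC=C(C)O[C@]3(C)CC[C@@H]12 | intermediate |
| 7 | 3β-O-(imidazol-1-ylthiocarbonyl) derivative of 6 | CC(C)(C)[Si](C)(C)OC[C@]1(C)[C@@H](OC(=S)n4ccnc4)CC[C@]2(C)[C@H]3CC=C(C)O[C@]3(C)CC[C@@H]12 | intermediate |
| 8 | 18-(tert-butyldimethylsilyloxy)-8α,13-epoxy-14,15-dinorlabd-12-ene | CC(C)(C)[Si](C)(C)OC[C@]1(C)CCC[C@]2(C)[C@H]3CC=C(C)O[C@]3(C)CC[C@@H]12 | intermediate |
| 9 | 18-(tert-butyldimethylsilyloxy)-8α-hydroxy-14,15-dinorlabdan-13-one | CC(C)(C)[Si](C)(C)OC[C@]1(C)CCC[C@]2(C)[C@@H](CCC(C)=O)[C@](C)(O)CC[C@@H]12 | intermediate |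
| 10 | triethyl phosphonoacetate | CCOC(=O)CP(=O)(OCC)OCC | starting material |
| 11 | ethyl (13E)-18-(tert-butyldimethylsilyloxy)-8α-hydroxylabd-13-en-15-oate | CC(C)(C)[Si](C)(C)OC[C@]1(C)CCC[C@]2(C)[C@@H](CC/C(C)=C/C(=O)OCC)[C@](C)(O)CC[C@@H]12 | intermediate |
| 12 | ethyl (13E)-8α,18-dihydroxylabd-13-en-15-oate | OC[C@]1(C)CCC[C@]2(C)[C@@H](CC/C(C)=C/C(=O)OCC)[C@](C)(O)CC[C@@H]12 | intermediate |
| 13 | (13E)-8α,18-dihydroxylabd-13-en-15-oic acid | OC[C@]1(C)CCC[C@]2(C)[C@@H](CC/C(C)=C/C(=O)O)[C@](C)(O)CC[C@@H]12 | intermediate |
| 14 | acetic (13E)-18-acetoxy-8α-hydroxylabd-13-en-15-oic anhydride | CC(=O)OC[C@]1(C)CCC[C@]2(C)[C@@H](CC/C(C)=C/C(=O)OC(C)=O)[C@](C)(O)CC[C@@H]12 | intermediate |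
| 15 | (13E)-18-acetoxy-8α-hydroxylabd-13-en-15-oic acid | CC(=O)OC[C@]1(C)CCC[C@]2(C)[C@@H](CC/C(C)=C/C(=O)O)[C@](C)(O)CC[C@@H]12 | target |

Total step count: 10. Longest linear sequence: 10 steps (1 to 15).

**Steps most likely to fail**

**Step 4.** The cascade may end early. The Lewis acid can tie up the carbonyl oxygen so that C8 loses a proton instead of being captured, a hydride can shift from C3 to C4, or only ring A may close.

The fallback sets out from 5 and returns at 6.
- The epoxide is opened homolytically with titanocene(III) chloride (Cp2TiCl2, Mn, THF, rt).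
- The tertiary C4 radical closes rings A and B by two 6-endo radical additions, and titanium-mediated β-hydride loss at C8 ends the sequence.
- This should give 3β-hydroxy-18-(tert-butyldimethylsilyloxy)-14,15-dinorlabd-8(17)-en-13-one F1; an unactivated dialkyl ketone is not reduced by this reagent.
- Catalytic p-TsOH in CH2Cl2 at 0 °C then protonates the exocyclic alkene. The ketone oxygen closes on C8 from the α face, away from the axial C10 methyl, and proton loss gives 6.
- Carbocycle formation and oxygen capture are thus separated, and no strong Lewis acid competes for the carbonyl.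
- In this variant C4 is set not by inversion but by the preference of the larger CH2OSi group for the equatorial site of the chair.

**Step 1.** Site selectivity among the three trisubstituted alkenes may be poor, the new alcohol may be oxidised further, and the ketone may slowly be oxidised at its α position.

The fallback sets out from 1 and returns at 2.
- Cross-metathesis of the terminal isopropylidene group with excess methacrolein (Hoveyda–Grubbs II catalyst, CH2Cl2, 40 °C) is used; the internal alkenes, which carry two chain substituents, are far less reactive.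
- This should give (2E,6E,10E)-2,6,10-trimethyl-14-oxopentadeca-2,6,10-trienal F2.
- Chemoselective 1,2-reduction of the aldehyde with LiAlH(Ot-Bu)3 in THF at −78 °C then gives 2 with the ketone untouched.

**Step 8.** Geometric discrimination at a methyl ketone may be weak, the reaction may be slow because the carbonyl hides as the hemiketal, and water may be lost back to the enol ether.

The fallback sets out from 9 and returns at 12, and hence 13, under the conditions of step 9. It replaces carbonyl olefination by the alkyne route with Negishi carboalumination.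
- N-(trimethylsilyl)imidazole silylates the tertiary hydroxyl without enolising the ketone and gives 18-(tert-butyldimethylsilyloxy)-8α-(trimethylsilyloxy)-14,15-dinorlabdan-13-one F3.
- Kinetic deprotonation at the methyl group (LDA, THF, −78 °C) and trapping with ClP(O)(OEt)2 give the terminal enol diethyl phosphate F4.
- More LDA eliminates F4 in the same flask to the terminal alkyne (C12–C≡CH) F5.
- Me3Al with Cp2ZrCl2 in ClCH2CH2Cl adds CH3 and Al syn across the alkyne, giving the (E)-dimethylalkenylalane F6.
- Ethyl chloroformate converts F6 with retention into ethyl (13E)-18-(tert-butyldimethylsilyloxy)-8α-(trimethylsilyloxy)labd-13-en-15-oate F7.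
- TBAF removes both silyl groups to give 12, and LiOH gives 13.

**Further compounds**

F1 | step 4 | 3β-hydroxy-18-(tert-butyldimethylsilyloxy)-14,15-dinorlabd-8(17)-en-13-one | CC(C)(C)[Si](C)(C)OC[C@]1(C)[C@@H](O)CC[C@]2(C)[C@@H](CCC(C)=O)C(=C)CC[C@@H]12
F2 | step 1 | (2E,6E,10E)-2,6,10-trimethyl-14-oxopentadeca-2,6,10-trienal | CC(=O)CC/C=C(\C)CC/C=C(\C)CC/C=C(\C)C=O
F3 | step 8 | 18-(tert-butyldimethylsilyloxy)-8α-(trimethylsilyloxy)-14,15-dinorlabdan-13-one | CC(C)(C)[Si](C)(C)OC[C@]1(C)CCC[C@]2(C)[C@@H](CCC(C)=O)[C@](C)(O[Si](C)(C)C)CC[C@@H]12
F4 | step 8 | terminal enol diethyl phosphate of F3 | CC(C)(C)[Si](C)(C)OC[C@]1(C)CCC[C@]2(C)[C@@H](CCC(=C)OP(=O)(OCC)OCC)[C@](C)(O[Si](C)(C)C)CC[C@@H]12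
F5 | step 8 | terminal alkyne (C12–C≡CH) with 8α-OSiMe3 and 18-OTBS | CC(C)(C)[Si](C)(C)OC[C@]1(C)CCC[C@]2(C)[C@@H](CCC#C)[C@](C)(O[Si](C)(C)C)CC[C@@H]12
F6 | step 8 | (E)-dimethylalkenylalane from F5 | CC(C)(C)[Si](C)(C)OC[C@]1(C)CCC[C@]2(C)[C@@H](CC/C(C)=C/[Al](C)C)[C@](C)(O[Si](C)(C)C)CC[C@@H]12
F7 | step 8 | ethyl (13E)-18-(tert-butyldimethylsilyloxy)-8α-(trimethylsilyloxy)labd-13-en-15-oate | CC(C)(C)[Si](C)(C)OC[C@]1(C)CCC[C@]2(C)[C@@H](CC/C(C)=C/C(=O)OCC)[C@](C)(O[Si](C)(C)C)CC[C@@H]12
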